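**Plan**
Lactone numbering: O1, C2 (C=O), C3 (quaternary; OH and benzylic C7), C4, C5 (CH2); C6 is the carbinol carbon on C4. C5 is a lone CH2 between O1 and C4, and C4 is enolisable once C6 is an aryl ketone, so C5 can be formaldehyde.
Cuts: C6–OH back to the ketone; C4–C5 and O1–C2 in one operation (aldol with formaldehyde, then lactonisation of a 4-aryl-4-oxobutanoate); C6–aryl (acid chloride plus arylzinc); C3–C7 (enolate benzylation).
Forward: (S)-malic acid gives the C2–C3–C4–C6 chain as a pivalaldehyde dioxolanone; benzylation at C3, acylation of the arylzinc at C6, methanolysis and O-protection give the open-chain keto ester; the lactone ring closes in the key step; ketone reduction and hydrogenolysis finish.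
Stereochemistry: C3 from (S)-malic acid (alkylation with retention via the dioxolanone); C4 by thermodynamic equilibration against C3 (aroyl trans to benzyl); C6 by reagent-controlled Corey–Bakshi–Shibata reduction. The target is (3S,4R,6R).
Protection: benzyl ethers on both phenols and a benzyloxymethyl ether on the tertiary alcohol, so that the acid-sensitive benzylic alcohol is unveiled only by a final neutral hydrogenolysis.

Key step: step 9

Remark: formaldehyde is introduced as paraformaldehyde, which the amidine base depolymerises in the flask; 4-(benzyloxy)-3-methoxybenzyl alcohol is taken as a purchased material.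

**Route**

Step 1
Reactants: 1 (S)-malic acid; 2 pivalaldehyde
Product: 3 [(2S,4S)-2-tert-butyl-5-oxo-1,3-dioxolan-4-yl]acetic acid (tert-butyl cis to CH2CO2H)
Conditions: t-BuCHO (1.5 equiv), TsOH·H2O (cat.), H2SO4 (cat.), pentane, reflux, Dean–Stark; recrystallisation
Reagents that add atoms: none
Why: Acid-catalysed acetalisation of the α-hydroxy acid unit with azeotropic water removal closes the five-membered dioxolanone, and the acetal centre should settle cis to the CH2CO2H group under thermodynamic control, crystallisation completing the enrichment.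

Step 2
Reactants: 4 4-(benzyloxy)-3-methoxybenzyl alcohol
Product: 5 4-(benzyloxy)-3-methoxybenzyl bromide
Conditions: PBr3 (0.4 equiv), Et2O, 0 °C
Reagents that add atoms: phosphorus tribromide, BrP(Br)Br
Why: Bromide displaces the activated phosphite ester of an electron-rich benzylic alcohol (nucleophilic substitution), a standard conversion that leaves the aryl benzyl ether untouched.

Step 3
Reactants: 3 [(2S,4S)-2-tert-butyl-5-oxo-1,3-dioxolan-4-yl]acetic acid; 5 4-(benzyloxy)-3-methoxybenzyl bromide
Product: 7 [(2S,4S)-4-[4-(benzyloxy)-3-methoxybenzyl]-2-tert-butyl-5-oxo-1,3-dioxolan-4-yl]acetic acid (arylmethyl trans to tert-butyl), via dilithium enolate carboxylate 6 (not isolated)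
Conditions: LiN(SiMe3)2 (2.2 equiv), THF, −78 °C; 5 (1.1 equiv), −78 → −40 °C; 1 M HCl work-up
Reagents that add atoms: none
Why: Dianion alkylation with self-regeneration of the stereocentre: the benzylic bromide should attack the dioxolanone enolate on the face opposite the tert-butyl group, so the arylmethyl group takes the place of the former hydrogen and the malic acid configuration is carried into the quaternary centre with retention.

Step 4
Reactants: 7 [(2S,4S)-4-[4-(benzyloxy)-3-methoxybenzyl]-2-tert-butyl-5-oxo-1,3-dioxolan-4-yl]acetic acid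
Product: 8 [(2S,4S)-4-[4-(benzyloxy)-3-methoxybenzyl]-2-tert-butyl-5-oxo-1,3-dioxolan-4-yl]acetyl chloride
Conditions: (COCl)2 (1.5 equiv), DMF (cat.), CH2Cl2, 0 °C → rt; evaporate, use crude
Reagents that add atoms: oxalyl chloride, ClC(=O)C(Cl)=O
Why: Vilsmeier-type activation of the carboxylic acid gives the acid chloride under conditions that the acyl acetal and the benzyl ether tolerate, and no stereocentre is involved.

Step 5
Reactants: 9 4-bromo-2-methoxyphenol
Product: 10 1-(benzyloxy)-4-bromo-2-methoxybenzene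
Conditions: BnBr, K2CO3, DMF, rt
Reagents that add atoms: benzyl bromide, BrCc1ccccc1
Why: Williamson etherification of the phenoxide installs a benzyl ether that withstands organolithium, acid and amidine base and leaves by hydrogenolysis.

Step 6
Reactants: 8 [(2S,4S)-4-[4-(benzyloxy)-3-methoxybenzyl]-2-tert-butyl-5-oxo-1,3-dioxolan-4-yl]acetyl chloride; 10 1-(benzyloxy)-4-bromo-2-methoxybenzene
Product: 13 (2S,5S)-5-[4-(benzyloxy)-3-methoxybenzyl]-5-{2-[4-(benzyloxy)-3-methoxyphenyl]-2-oxoethyl}-2-tert-butyl-1,3-dioxolan-4-one, via aryllithium 11 (not isolated), via arylzinc chloride 12 (not isolated)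
Conditions: 10, n-BuLi, THF, −78 °C; ZnCl2 (THF), −78 → 0 °C; then 8, Pd(PPh3)4 (5 mol %), THF, 0 °C → rt
Reagents that add atoms: none
Why: Negishi acylation: bromine–lithium exchange (para to the benzyloxy group) and transmetalation give an arylzinc chloride that couples with the acid chloride under zerovalent palladium catalysis, while being too unreactive to add to the dioxolanone carbonyl or to the product ketone, so the quaternary centre is untouched.

Step 7
Reactants: 13 (2S,5S)-5-[4-(benzyloxy)-3-methoxybenzyl]-5-{2-[4-(benzyloxy)-3-methoxyphenyl]-2-oxoethyl}-2-tert-butyl-1,3-dioxolan-4-one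
Product: 14 methyl (2S)-2-[4-(benzyloxy)-3-methoxybenzyl]-4-[4-(benzyloxy)-3-methoxyphenyl]-2-hydroxy-4-oxobutanoate
Conditions: HCl (1.25 M in MeOH), rt → 40 °C; NaHCO3 work-up
Reagents that add atoms: methanol, CO
Why: Acid-catalysed methanolysis (transacetalisation and esterification) opens the dioxolanone to the methyl ester and tertiary alcohol without base, so the β-hydroxy ketone cannot undergo retro-aldol cleavage and C3 keeps its configuration.

Step 8
Reactants: 14 methyl (2S)-2-[4-(benzyloxy)-3-methoxybenzyl]-4-[4-(benzyloxy)-3-methoxyphenyl]-2-hydroxy-4-oxobutanoate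
Product: 15 methyl (2S)-2-[(benzyloxy)methoxy]-2-[4-(benzyloxy)-3-methoxybenzyl]-4-[4-(benzyloxy)-3-methoxyphenyl]-4-oxobutanoate
Conditions: BnOCH2Cl (3 equiv), i-Pr2NEt (4 equiv), Bu4NI (cat.), ClCH2CH2Cl, 50 °C
Reagents that add atoms: benzyl chloromethyl ether, ClCOCc1ccccc1
Why: Iodide-catalysed O-alkylation of the hindered tertiary alcohol with a reactive α-chloro ether gives the benzyloxymethyl acetal, the amine being too weak to form the alkoxide that would trigger retro-aldol cleavage.

Step 9
Reactants: 15 methyl (2S)-2-[(benzyloxy)methoxy]-2-[4-(benzyloxy)-3-methoxybenzyl]-4-[4-(benzyloxy)-3-methoxyphenyl]-4-oxobutanoate; 16 formaldehyde (as paraformaldehyde)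
Product: 19 (3S,4S)-4-[4-(benzyloxy)-3-methoxybenzoyl]-3-[(benzyloxy)methoxy]-3-[4-(benzyloxy)-3-methoxybenzyl]dihydrofuran-2(3H)-one (aroyl trans to benzyl), via aldol adduct 17 (not isolated), via C4-epimeric lactone 18 (not isolated)
Conditions: (CH2O)n (1.5 equiv), DBU (0.2 equiv), THF–DMSO, 0 °C → rt; AcOH quench
Reagents that add atoms: none
Why: DBU reversibly enolises the aryl ketone at C4, the only enolisable position because C3 is quaternary and the other ketone substituent is aryl; the enolate adds to formaldehyde (crossed aldol hydroxymethylation) to form C4–C5, and the primary alkoxide attacks the methyl ester in a 5-exo-trig acyl substitution that forms O1–C2 and releases methoxide, which turns the base over. The closest known reaction type is the base-mediated hydroxymethylation of 3-aroylpropionic acids and esters with formaldehyde, which gives 4-aroylbutyrolactones. C4 is set by thermodynamic control: its hydrogen stays α to the ketone in the lactone, so 18 and 19 interconvert through the enolate and the aroyl group should settle trans to the C3 benzyl group (the larger of the two C3 substituents) and cis to the alkoxy group, while C3 cannot epimerise. The step needs aldol addition and ring closure to outrun E1cB loss of the C3 alkoxy group from the C4 enolate and β-elimination of the lactone carboxylate from C5; the poor leaving ability of the acetal-type alkoxide, the catalytic amount of a non-nucleophilic base, the low temperature and the high electrophilicity of formaldehyde are relied on for this. The benzyloxymethyl ether also blocks retro-aldol cleavage of C3–C4, and a second hydroxymethylation at C4 is disfavoured because it would place a quaternary centre next to the quaternary C3 and is reversible.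

Step 10
Reactants: 19 (3S,4S)-4-[4-(benzyloxy)-3-methoxybenzoyl]-3-[(benzyloxy)methoxy]-3-[4-(benzyloxy)-3-methoxybenzyl]dihydrofuran-2(3H)-one
Product: 20 (3S,4R)-3-[(benzyloxy)methoxy]-3-[4-(benzyloxy)-3-methoxybenzyl]-4-[(R)-[4-(benzyloxy)-3-methoxyphenyl](hydroxy)methyl]dihydrofuran-2(3H)-one
Conditions: (S)-1-methyl-3,3-diphenyltetrahydro-3H-pyrrolo[1,2-c][1,3,2]oxazaborole [(S)-Me-CBS] (20 mol %), BH3·SMe2 (1.0 equiv), THF, −20 °C; MeOH, then pH 7 buffer
Reagents that add atoms: none
Why: Corey–Bakshi–Shibata reduction: with the aryl group as the large substituent the (S)-oxazaborolidine–borane complex should deliver hydride to the face that gives the (R)-carbinol (the sense in which acetophenone gives (R)-1-phenylethanol), setting C6 under reagent control while the lactone and the acetal survive at low temperature and the non-basic work-up avoids translactonisation.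

Step 11
Reactants: 20 (3S,4R)-3-[(benzyloxy)methoxy]-3-[4-(benzyloxy)-3-methoxybenzyl]-4-[(R)-[4-(benzyloxy)-3-methoxyphenyl](hydroxy)methyl]dihydrofuran-2(3H)-one
Product: 22 (3S,4R)-3-hydroxy-4-[(R)-hydroxy(4-hydroxy-3-methoxyphenyl)methyl]-3-(4-hydroxy-3-methoxybenzyl)dihydrofuran-2(3H)-one (target), via O-hydroxymethyl hemiacetal 21 (not isolated)
Conditions: H2 (1 atm), 10 % Pd/C, EtOAc–MeOH, rt
Reagents that add atoms: none
Why: Catalytic hydrogenolysis cleaves the two aryl benzyl ethers and the benzyl group of the acetal (whose hemiacetal then loses formaldehyde) under neutral conditions, where a secondary benzylic alcohol reacts much more slowly than benzyl ethers, so the acid-labile C6 carbinol and the lactone should remain intact.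

**Compound list**

1 | (S)-malic acid | OC(=O)C[C@H](O)C(=O)O | starting material
2 | pivalaldehyde | CC(C)(C)C=O | starting material
3 | [(2S,4S)-2-tert-butyl-5-oxo-1,3-dioxolan-4-yl]acetic acid (cis) | OC(=O)C[C@@H]1O[C@H](C(C)(C)C)OC1=O | intermediate
4 | 4-(benzyloxy)-3-methoxybenzyl alcohol | COc1cc(CO)ccc1OCc1ccccc1 | starting material
5 | 4-(benzyloxy)-3-methoxybenzyl bromide | COc1cc(CBr)ccc1OCc1ccccc1 | intermediate
6 | dilithium enolate carboxylate of 3 | [Li+].[Li+].[O-]C(=O)CC1=C([O-])O[C@@H](C(C)(C)C)O1 | intermediate (not isolated)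
7 | [(2S,4S)-4-[4-(benzyloxy)-3-methoxybenzyl]-2-tert-butyl-5-oxo-1,3-dioxolan-4-yl]acetic acid (arylmethyl trans to tert-butyl) | OC(=O)C[C@]1(Cc2ccc(OCc3ccccc3)c(OC)c2)O[C@H](C(C)(C)C)OC1=O | intermediate
8 | [(2S,4S)-4-[4-(benzyloxy)-3-methoxybenzyl]-2-tert-butyl-5-oxo-1,3-dioxolan-4-yl]acetyl chloride | ClC(=O)C[C@]1(Cc2ccc(OCc3ccccc3)c(OC)c2)O[C@H](C(C)(C)C)OC1=O | intermediate
9 | 4-bromo-2-methoxyphenol | COc1cc(Br)ccc1O | starting material
10 | 1-(benzyloxy)-4-bromo-2-methoxybenzene | COc1cc(Br)ccc1OCc1ccccc1 | intermediate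
11 | [4-(benzyloxy)-3-methoxyphenyl]lithium | [Li]c1ccc(OCc2ccccc2)c(OC)c1 | intermediate (not isolated)
12 | [4-(benzyloxy)-3-methoxyphenyl]zinc chloride | Cl[Zn]c1ccc(OCc2ccccc2)c(OC)c1 | intermediate (not isolated)
13 | (2S,5S)-5-[4-(benzyloxy)-3-methoxybenzyl]-5-{2-[4-(benzyloxy)-3-methoxyphenyl]-2-oxoethyl}-2-tert-butyl-1,3-dioxolan-4-one | COc1cc(ccc1OCc1ccccc1)C(=O)C[C@]1(Cc2ccc(OCc3ccccc3)c(OC)c2)O[C@H](C(C)(C)C)OC1=O | intermediate
14 | methyl (2S)-2-[4-(benzyloxy)-3-methoxybenzyl]-4-[4-(benzyloxy)-3-methoxyphenyl]-2-hydroxy-4-oxobutanoate | COc1cc(C[C@@](O)(C(=O)OC)CC(=O)c2ccc(OCc3ccccc3)c(OC)c2)ccc1OCc1ccccc1 | intermediate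
15 | methyl (2S)-2-[(benzyloxy)methoxy]-2-[4-(benzyloxy)-3-methoxybenzyl]-4-[4-(benzyloxy)-3-methoxyphenyl]-4-oxobutanoate | COc1cc(C[C@@](OCOCc3ccccc3)(C(=O)OC)CC(=O)c2ccc(OCc3ccccc3)c(OC)c2)ccc1OCc1ccccc1 | intermediate
16 | formaldehyde (used as paraformaldehyde) | C=O | starting material
17 | methyl (2S)-2-[(benzyloxy)methoxy]-2-[4-(benzyloxy)-3-methoxybenzyl]-4-[4-(benzyloxy)-3-methoxyphenyl]-3-(hydroxymethyl)-4-oxobutanoate (both epimers at the new centre) | COc1cc(C[C@@](OCOCc3ccccc3)(C(=O)OC)C(CO)C(=O)c2ccc(OCc3ccccc3)c(OC)c2)ccc1OCc1ccccc1 | intermediate (not isolated)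
18 | (3S,4R)-4-[4-(benzyloxy)-3-methoxybenzoyl]-3-[(benzyloxy)methoxy]-3-[4-(benzyloxy)-3-methoxybenzyl]dihydrofuran-2(3H)-one (aroyl cis to benzyl) | COc1cc(C[C@@]2(OCOCc3ccccc3)C(=O)OC[C@H]2C(=O)c2ccc(OCc3ccccc3)c(OC)c2)ccc1OCc1ccccc1 | intermediate (not isolated)
19 | (3S,4S)-4-[4-(benzyloxy)-3-methoxybenzoyl]-3-[(benzyloxy)methoxy]-3-[4-(benzyloxy)-3-methoxybenzyl]dihydrofuran-2(3H)-one (aroyl trans to benzyl) | COc1cc(C[C@@]2(OCOCc3ccccc3)C(=O)OC[C@@H]2C(=O)c2ccc(OCc3ccccc3)c(OC)c2)ccc1OCc1ccccc1 | intermediate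
20 | (3S,4R)-3-[(benzyloxy)methoxy]-3-[4-(benzyloxy)-3-methoxybenzyl]-4-[(R)-[4-(benzyloxy)-3-methoxyphenyl](hydroxy)methyl]dihydrofuran-2(3H)-one | COc1cc(C[C@@]2(OCOCc3ccccc3)C(=O)OC[C@@H]2[C@@H](O)c2ccc(OCc3ccccc3)c(OC)c2)ccc1OCc1ccccc1 | intermediate
21 | (3S,4R)-3-(hydroxymethoxy)-4-[(R)-hydroxy(4-hydroxy-3-methoxyphenyl)methyl]-3-(4-hydroxy-3-methoxybenzyl)dihydrofuran-2(3H)-one | COc1cc(C[C@@]2(OCO)C(=O)OC[C@@H]2[C@@H](O)c2ccc(O)c(OC)c2)ccc1O | intermediate (not isolated)
22 | (3S,4R)-3-hydroxy-4-[(R)-hydroxy(4-hydroxy-3-methoxyphenyl)methyl]-3-(4-hydroxy-3-methoxybenzyl)dihydrofuran-2(3H)-one | COc1cc(C[C@@]2(O)C(=O)OC[C@@H]2[C@@H](O)c2ccc(O)c(OC)c2)ccc1O | target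

**Count**
Total steps: 11. Longest linear sequence: 9 steps from (S)-malic acid (steps 1, 3, 4, 6, 7, 8, 9, 10, 11).

**Steps most likely to fail**

Step 9. β-Elimination may outrun the tandem: the C4 enolate can expel the C3 alkoxy group (E1cB), or the closed lactone can lose its carboxylate from C5, and equilibration at C4 may stop short. The fallback sets out from 15 and returns at 19, forming C4–C5 without base. In-situ-quench enolisation (LiN(SiMe3)2, Me3SiCl, THF, −78 °C), cold enough that the lithium enolate should not eliminate, gives the (Z)-trimethylsilyl enol ether F1. A Mukaiyama aldol with aqueous formaldehyde and catalytic Yb(OTf)3 in THF–water then gives hydroxy ester 17, now isolated. Catalytic camphorsulfonic acid in CH2Cl2 closes the lactone to a mixture of 18 and 19, and brief exposure to Et3N, or chromatography with recycling of 18, brings the material to 19.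

Step 10. Facial selectivity may be poor, because the branched C4 substituent can rival the aryl group as the large group and the inherent bias of the substrate may oppose the catalyst. The fallback sets out from 19 and returns at 20. Substrate-controlled reduction with Zn(BH4)2 (Et2O, −20 °C, non-basic) is followed by separation of the C6 epimers. The unwanted (6S)-alcohol F2 is inverted by Mitsunobu reaction (4-nitrobenzoic acid, PPh3, DIAD, THF, 0 °C) to the (6R)-4-nitrobenzoate F3, whose mild methanolysis (K2CO3, MeOH, 0 °C) gives 20.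

Step 11. Over-reduction is the risk: hydrogenolysis of the electron-rich C6 benzylic C–O bond may compete during the slow cleavage of the hindered acetal. The fallback sets out from 19 and returns at 22 by changing the order of events. Hydrogenolysis at the ketone stage (H2, 10 % Pd/C, EtOAc), where no benzylic alcohol exists, passes through the O-hydroxymethyl hemiacetal F4 to the keto triol F5. The aryl ketone is then reduced last by Noyori asymmetric transfer hydrogenation with RuCl(p-cymene)[(R,R)-TsDPEN] (TsDPEN = N-tosyl-1,2-diphenylethylenediamine) in HCO2H–Et3N (5:2). This acidic medium tolerates the free phenols and the tertiary alcohol and should give the (R)-carbinol 22.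

**Further compounds**
F1 | step 9 | methyl (2S,3Z)-2-[(benzyloxy)methoxy]-2-[4-(benzyloxy)-3-methoxybenzyl]-4-[4-(benzyloxy)-3-methoxyphenyl]-4-[(trimethylsilyl)oxy]but-3-enoate | COc1cc(C[C@@](OCOCc3ccccc3)(C(=O)OC)/C=C(\O[Si](C)(C)C)c2ccc(OCc3ccccc3)c(OC)c2)ccc1OCc1ccccc1
F2 | step 10 | (3S,4R)-3-[(benzyloxy)methoxy]-3-[4-(benzyloxy)-3-methoxybenzyl]-4-[(S)-[4-(benzyloxy)-3-methoxyphenyl](hydroxy)methyl]dihydrofuran-2(3H)-one | COc1cc(C[C@@]2(OCOCc3ccccc3)C(=O)OC[C@@H]2[C@H](O)c2ccc(OCc3ccccc3)c(OC)c2)ccc1OCc1ccccc1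
F3 | step 10 | (R)-[4-(benzyloxy)-3-methoxyphenyl]{(3R,4S)-4-[(benzyloxy)methoxy]-4-[4-(benzyloxy)-3-methoxybenzyl]-5-oxotetrahydrofuran-3-yl}methyl 4-nitrobenzoate | COc1cc(C[C@@]2(OCOCc3ccccc3)C(=O)OC[C@@H]2[C@@H](OC(=O)c3ccc(cc3)[N+](=O)[O-])c2ccc(OCc3ccccc3)c(OC)c2)ccc1OCc1ccccc1
F4 | step 11 | (3S,4S)-3-(hydroxymethoxy)-4-(4-hydroxy-3-methoxybenzoyl)-3-(4-hydroxy-3-methoxybenzyl)dihydrofuran-2(3H)-one | COc1cc(C[C@@]2(OCO)C(=O)OC[C@@H]2C(=O)c2ccc(O)c(OC)c2)ccc1O
F5 | step 11 | (3S,4S)-3-hydroxy-4-(4-hydroxy-3-methoxybenzoyl)-3-(4-hydroxy-3-methoxybenzyl)dihydrofuran-2(3H)-one | COc1cc(C[C@@]2(O)C(=O)OC[C@@H]2C(=O)c2ccc(O)c(OC)c2)ccc1O
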